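**Assumption:** the target has no stereocentre and no stereogenic double bond, so it is one achiral compound and no stereocontrol is needed.

## Retrosynthetic overview

1. Target ⇐ double O-methylation of the unsymmetrical 2,5-dihydroxy-3,6-bis(indol-3-yl)-1,4-benzoquinone, done in the same flask as the ring formation.
2. Quinone ring ⇐ head-to-tail crossed double Claisen (Claisen, then Dieckmann) of two different indol-3-ylpyruvate esters, as in the biosynthetic dimerisation of indolepyruvate. The 2-(1,1-dimethylallyl) group is already on one partner, so no late prenylation of a symmetric dimer is needed.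
3. Prenylated pyruvate ester ⇐ C3-alkylation of 2-(1,1-dimethylallyl)indole with a nitrosoacrylate, then deoximation; that indole ⇐ Fischer synthesis.
4. Unsubstituted pyruvate ester ⇐ esterification of commercial indole-3-pyruvic acid.
5. Ring order: pyrrole ring of the prenylated indole first (Fischer), quinone ring last; the second indole is bought.

## Route

Step 1
Reactants: 1 phenylhydrazine; 2 3,3-dimethylpent-4-en-2-one
Product: 4 2-(2-methylbut-3-en-2-yl)-1H-indole, via phenylhydrazone 3 (not isolated)
Conditions: cat. AcOH, EtOH, 80 °C; evaporate; ZnCl2 (3 equiv), xylene, 140 °C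
Reagents that add atoms: none
Why: Fischer indole synthesis: ketone 2 can form an ene-hydrazine only toward its methyl group, so the [3,3]-sigmatropic shift, cyclisation and loss of NH3 give the 2-substituted, 3-unsubstituted indole, and the Lewis acid ZnCl2 should spare the monosubstituted alkene on the quaternary carbon; no stereocentre is formed.

Step 2
Reactants: 4 2-(2-methylbut-3-en-2-yl)-1H-indole; 5 ethyl 3-bromo-2-(hydroxyimino)propanoate
Product: 7 ethyl 2-(hydroxyimino)-3-[2-(2-methylbut-3-en-2-yl)-1H-indol-3-yl]propanoate, via nitrosoalkene 6 (not isolated)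
Conditions: Na2CO3 (5 equiv), CH2Cl2, 23 °C; 5 (1.5 equiv) added over 6 h
Reagents that add atoms: none
Why: Na2CO3 eliminates HBr from 5 to the nitrosoalkene 6, a very reactive heterodiene and Michael acceptor that is attacked by the free C3 of 4 (conjugate addition or [4+2] cycloaddition, then ring-opening on rearomatisation), the standard nitrosoalkene alkylation of indoles; slow addition limits oligomerisation of 6 and the oxime geometry is of no consequence.

Step 3
Reactants: 7 ethyl 2-(hydroxyimino)-3-[2-(2-methylbut-3-en-2-yl)-1H-indol-3-yl]propanoate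
Product: 9 ethyl 3-[2-(2-methylbut-3-en-2-yl)-1H-indol-3-yl]-2-oxopropanoate, via imine 8 (not isolated)
Conditions: TiCl3 (15% aq., 2.5 equiv), NH4OAc, THF–H2O, 0 → 23 °C, N2
Reagents that add atoms: water, O
Why: Reductive deoximation: trivalent titanium cleaves the N–O bond by two one-electron transfers and the NH-imine 8 (in equilibrium with its indole-conjugated enamine) hydrolyses in the buffered medium to the α-keto ester, which exists mainly as its enol; ester, indole and alkene are inert.

Step 4
Reactants: 10 3-(1H-indol-3-yl)-2-oxopropanoic acid (indole-3-pyruvic acid)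
Product: 11 methyl 3-(1H-indol-3-yl)-2-oxopropanoate
Conditions: MeOH, cat. H2SO4, 23 °C, N2, dark
Reagents that add atoms: methanol, CO
Why: Fischer esterification (acid-catalysed acyl substitution in excess methanol); the indole and the largely enolised α-keto group tolerate catalytic acid at 23 °C.

Step 5
Reactants: 9 ethyl 3-[2-(2-methylbut-3-en-2-yl)-1H-indol-3-yl]-2-oxopropanoate (1 equiv); 11 methyl 3-(1H-indol-3-yl)-2-oxopropanoate (3 equiv)
Product: 14 3-(1H-indol-3-yl)-2,5-dimethoxy-6-[2-(2-methylbut-3-en-2-yl)-1H-indol-3-yl]cyclohexa-2,5-diene-1,4-dione, via triketo ester 12 (not isolated), via dihydroxyquinone 13 (not isolated)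
Conditions: NaH (1.05 equiv per keto ester), THF, 0 °C; sodium enolate of 11 added over 4 h to that of 9 at 65 °C; 0 °C, HCl/dioxane (1 equiv per NaH); MeOH, TMSCHN2 (excess), 0 → 23 °C; chromatography
Reagents that add atoms: (trimethylsilyl)diazomethane, C[Si](C)(C)C=[N+]=[N-]
Why: Proposed new method: with both α-keto esters held as sodium enolates there is no free ketone for the usual aldol–lactonisation, so the remaining C–C bond formation is Claisen attack of the unhindered benzylic carbon of 11 on the sodium-chelated ester of 9 (giving 12), followed by a 6-exo-trig Dieckmann closure of the hindered 9-derived carbon onto the methyl ester to give the tetraone, that is the dianion of 13, each acylation being made irreversible by deprotonation; excess 11 makes the cross-dimer the main fate of 9 (the self-dimer of 11 is removed at the end), and HCl then TMSCHN2 methylates only the two vinylogous-acid OH groups to the para-quinone dimethyl ether, leaving the indole NH untouched; closest known reaction types are the alkoxide-mediated double Claisen self-condensation of α-keto esters to 3,6-disubstituted 2,5-dihydroxy-1,4-benzoquinones, the head-to-tail dimerisation of indolepyruvate thioesters in the biosynthesis, and diazomethane methylation of vinylogous acids; no stereocentre is formed.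

## Compound list

1 | phenylhydrazine | NNc1ccccc1 | starting material
2 | 3,3-dimethylpent-4-en-2-one | CC(=O)C(C)(C)C=C | starting material
3 | 3,3-dimethylpent-4-en-2-one phenylhydrazone (not isolated; C=N geometry not relevant) | CC(=NNc1ccccc1)C(C)(C)C=C | intermediate
4 | 2-(2-methylbut-3-en-2-yl)-1H-indole | C=CC(C)(C)c1cc2ccccc2[nH]1 | intermediate
5 | ethyl 3-bromo-2-(hydroxyimino)propanoate | CCOC(=O)C(CBr)=NO | starting material
6 | ethyl 2-nitrosoprop-2-enoate (not isolated) | CCOC(=O)C(=C)N=O | intermediate
7 | ethyl 2-(hydroxyimino)-3-[2-(2-methylbut-3-en-2-yl)-1H-indol-3-yl]propanoate (oxime geometry not relevant) | CCOC(=O)C(=NO)Cc1c(C(C)(C)C=C)[nH]c2ccccc12 | intermediate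
8 | ethyl 2-imino-3-[2-(2-methylbut-3-en-2-yl)-1H-indol-3-yl]propanoate (not isolated) | CCOC(=O)C(=N)Cc1c(C(C)(C)C=C)[nH]c2ccccc12 | intermediate
9 | ethyl 3-[2-(2-methylbut-3-en-2-yl)-1H-indol-3-yl]-2-oxopropanoate | CCOC(=O)C(=O)Cc1c(C(C)(C)C=C)[nH]c2ccccc12 | intermediate
10 | 3-(1H-indol-3-yl)-2-oxopropanoic acid (indole-3-pyruvic acid) | OC(=O)C(=O)Cc1c[nH]c2ccccc12 | starting material
11 | methyl 3-(1H-indol-3-yl)-2-oxopropanoate | COC(=O)C(=O)Cc1c[nH]c2ccccc12 | intermediate
12 | methyl 3-(1H-indol-3-yl)-6-[2-(2-methylbut-3-en-2-yl)-1H-indol-3-yl]-2,4,5-trioxohexanoate (not isolated; present as its disodium bis-enolate, so C3 carries no configuration) | COC(=O)C(=O)C(c1c[nH]c2ccccc12)C(=O)C(=O)Cc1c(C(C)(C)C=C)[nH]c2ccccc12 | intermediate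
13 | 2,5-dihydroxy-3-(1H-indol-3-yl)-6-[2-(2-methylbut-3-en-2-yl)-1H-indol-3-yl]cyclohexa-2,5-diene-1,4-dione (not isolated) | C=CC(C)(C)c1[nH]c2ccccc2c1C1=C(O)C(=O)C(c2c[nH]c3ccccc23)=C(O)C1=O | intermediate
14 | 3-(1H-indol-3-yl)-2,5-dimethoxy-6-[2-(2-methylbut-3-en-2-yl)-1H-indol-3-yl]cyclohexa-2,5-diene-1,4-dione | C=CC(C)(C)c1[nH]c2ccccc2c1C1=C(OC)C(=O)C(c2c[nH]c3ccccc23)=C(OC)C1=O | target

## Step count and risks

Total steps: 5 (steps 1–3 and 5 in line, step 4 on the side branch).
Longest linear sequence: 4 steps (1 → 2 → 3 → 5).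

**Most likely to fail, first: step 5.** The enolates may still give aldol-derived butenolides, the Dieckmann closure next to the tert-alkyl-bearing indole may stall, self-dimer of 11 may dominate, or methylation may give some ortho-quinone isomer. The fallback drops the pyruvate dimerisation; it sets out from 4 and comes back at 14. Acetic-acid-promoted conjugate addition of 4 to commercial 2,5-dichloro-1,4-benzoquinone gives 2,5-dichloro-3-[2-(2-methylbut-3-en-2-yl)-1H-indol-3-yl]benzene-1,4-diol F1. DDQ oxidises this in the same flask to 2,5-dichloro-3-[2-(2-methylbut-3-en-2-yl)-1H-indol-3-yl]cyclohexa-2,5-diene-1,4-dione F2. Addition of commercial indole to the remaining free position of F2 (cat. HCl, THF) gives 2,5-dichloro-3-(1H-indol-3-yl)-6-[2-(2-methylbut-3-en-2-yl)-1H-indol-3-yl]benzene-1,4-diol F3, and DDQ again gives 2,5-dichloro-3-(1H-indol-3-yl)-6-[2-(2-methylbut-3-en-2-yl)-1H-indol-3-yl]cyclohexa-2,5-diene-1,4-dione F4. NaOMe in MeOH at 23 °C then replaces both vinylogous acyl chlorides by addition–elimination to give 14.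

**Second: step 1.** The hindered hydrazone may indolise sluggishly, and hot ZnCl2 may trigger cationic rearrangement or cyclisation of the 1,1-dimethylallyl group. The fallback builds the indole by reductive cyclisation instead; it sets out from 2 and comes back at 4. Palladium-catalysed α-arylation of the methyl group of 2 with commercial 1-bromo-2-nitrobenzene (Pd2(dba)3 as the source of zerovalent palladium, 2-(di-tert-butylphosphino)-2'-methylbiphenyl, K3PO4, cat. 4-methoxyphenol, toluene, 50 °C) gives 3,3-dimethyl-1-(2-nitrophenyl)pent-4-en-2-one F5. Fe powder in AcOH at 80 °C reduces the nitro group to 1-(2-aminophenyl)-3,3-dimethylpent-4-en-2-one F6, which condenses in the flask with loss of water to 4.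

**Third: step 3.** Trivalent titanium may over-reduce or pinacol-couple the α-keto ester, hydrolysis of the conjugated enamine may be slow, and the enol product is air-sensitive. The fallback reaches the keto ester by oxidation instead of deoximation; it sets out from 4 and comes back at 9. Sc(OTf)3-catalysed opening of commercial ethyl oxirane-2-carboxylate at its CH2 terminus by C3 of 4 (CH2Cl2, 23 °C) gives racemic ethyl 2-hydroxy-3-[2-(2-methylbut-3-en-2-yl)-1H-indol-3-yl]propanoate F7. Dess–Martin periodinane (CH2Cl2, 0 °C) oxidises the secondary alcohol to 9, removing the stereocentre.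

## Further compounds

F1 | step 5 | 2,5-dichloro-3-[2-(2-methylbut-3-en-2-yl)-1H-indol-3-yl]benzene-1,4-diol | C=CC(C)(C)c1[nH]c2ccccc2c1-c1c(Cl)c(O)cc(Cl)c1O
F2 | step 5 | 2,5-dichloro-3-[2-(2-methylbut-3-en-2-yl)-1H-indol-3-yl]cyclohexa-2,5-diene-1,4-dione | C=CC(C)(C)c1[nH]c2ccccc2c1C1=C(Cl)C(=O)C=C(Cl)C1=O
F3 | step 5 | 2,5-dichloro-3-(1H-indol-3-yl)-6-[2-(2-methylbut-3-en-2-yl)-1H-indol-3-yl]benzene-1,4-diol | C=CC(C)(C)c1[nH]c2ccccc2c1-c1c(Cl)c(O)c(-c2c[nH]c3ccccc23)c(Cl)c1O
F4 | step 5 | 2,5-dichloro-3-(1H-indol-3-yl)-6-[2-(2-methylbut-3-en-2-yl)-1H-indol-3-yl]cyclohexa-2,5-diene-1,4-dione | C=CC(C)(C)c1[nH]c2ccccc2c1C1=C(Cl)C(=O)C(c2c[nH]c3ccccc23)=C(Cl)C1=O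
F5 | step 1 | 3,3-dimethyl-1-(2-nitrophenyl)pent-4-en-2-one | C=CC(C)(C)C(=O)Cc1ccccc1[N+](=O)[O-]
F6 | step 1 | 1-(2-aminophenyl)-3,3-dimethylpent-4-en-2-one | C=CC(C)(C)C(=O)Cc1ccccc1N
F7 | step 3 | ethyl 2-hydroxy-3-[2-(2-methylbut-3-en-2-yl)-1H-indol-3-yl]propanoate (racemic) | CCOC(=O)C(O)Cc1c(C(C)(C)C=C)[nH]c2ccccc12
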